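## Retrosynthetic overview

1. Target ⇒ two molecules of the 12-membered α′-hydroxy enone lactone plus H2S. A catalyst-controlled double sulfa-Michael addition makes both C–S bonds and both C3 stereocentres in the last step.
2. Each lactone ring ⇒ closed at C4–C5 by a palladium-catalysed, copper-assisted thioester–vinylstannane acyl coupling. Both rings exist before the sulfide bridge is made.
3. Seco thioester ⇒ ester between a C5–C12 hydroxy thioester and (E)-3-(tributylstannyl)acrylic acid (from ethyl propiolate).
4. Hydroxy thioester ⇒ C8–C9 bond by palladium-catalysed alkyl–alkyl Suzuki coupling. The borane comes from (R)-pent-4-en-2-yl acetate ((R)-propylene oxide + vinyl Grignard, sets C12). The bromide is ethyl (S)-4-bromo-2-silyloxybutanoate (from (S)-α-hydroxy-γ-butyrolactone, sets C6).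
5. Order: three two-step branches → fragment union → 12-membered ring (step 10) → sulfide link (step 12).

Ring numbering used throughout: O1, C2 (lactone C=O), C3 (C–S), C4, C5 (ketone), C6 (C–OH), C7–C11, C12 (C–CH3). The target is C2-symmetric, (3S,6S,12R) in both halves.

Assumption: H2S is bought as its 0.8 M solution in THF, and the ligand enantiomer in step 12 is chosen so that the 3S,3'S sulfide is formed.

## Route

Step 1
Reactants: 1 (R)-2-methyloxirane; 2 vinylmagnesium bromide (CH2=CHMgBr)
Product: 3 (R)-pent-4-en-2-ol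
Conditions: CuI (10 mol %), THF, −30 → 0 °C; then sat. aq. NH4Cl
Reagents that add atoms: none
Why: Copper-catalysed Grignard opening of the terminal epoxide at the unsubstituted carbon (SN2), so the C–O stereocentre is not touched and its R configuration (later C12) is carried over.

Step 2
Reactants: 3 (R)-pent-4-en-2-ol
Product: 4 (R)-pent-4-en-2-yl acetate
Conditions: Ac2O, pyridine, DMAP (cat.), CH2Cl2, 0 °C → rt
Reagents that add atoms: acetic anhydride, CC(=O)OC(C)=O
Why: DMAP-catalysed O-acylation with retention; the acetate tolerates hydroboration and the Suzuki base and is removed at no extra cost in step 8.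

Step 3
Reactants: 5 (S)-3-hydroxyoxolan-2-one ((S)-α-hydroxy-γ-butyrolactone)
Product: 6 ethyl (S)-4-bromo-2-hydroxybutanoate
Conditions: HBr (g), EtOH, 0 °C → rt
Reagents that add atoms: hydrogen bromide, Br; ethanol, CCO
Why: Acid-mediated lactone opening, with bromide attacking the γ-CH2–O carbon (SN2) and Fischer esterification of the acid; the α-carbinol (later C6, S) is not involved.

Step 4
Reactants: 6 ethyl (S)-4-bromo-2-hydroxybutanoate
Product: 7 ethyl (S)-4-bromo-2-[(tert-butyldimethylsilyl)oxy]butanoate
Conditions: TBSOTf, 2,6-lutidine, CH2Cl2, −78 → 0 °C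
Reagents that add atoms: tert-butyldimethylsilyl trifluoromethanesulfonate, CC(C)(C)[Si](C)(C)OS(=O)(=O)C(F)(F)F
Why: Silyl ether formation with a non-nucleophilic base, which avoids N-alkylation by the primary bromide and leaves the stereocentre untouched.

Step 5
Reactants: 8 ethyl propiolate
Product: 9 ethyl (2E)-3-(tributylstannyl)prop-2-enoate
Conditions: Bu3SnH, LiN(iPr)2, THF, 0 °C; CuBr·SMe2, −78 °C; then 8, MeOH, −78 °C
Reagents that add atoms: tributyltin hydride, CCCC[SnH](CCCC)CCCC
Why: Syn stannylcupration of the ynoate places tin on the β-carbon, and protonation of the vinylcopper by MeOH at −78 °C before it can isomerise fixes the E geometry.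

Step 6
Reactants: 9 ethyl (2E)-3-(tributylstannyl)prop-2-enoate
Product: 10 (2E)-3-(tributylstannyl)prop-2-enoic acid
Conditions: LiOH·H2O, THF/MeOH/H2O, rt; then 1 M HCl to pH 4, 0 °C
Reagents that add atoms: lithium hydroxide, [Li+].[OH-]
Why: Saponification; the vinylstannane is stable to base and to brief cold acidification to pH 4, and the alkene geometry is unchanged.

Step 7
Reactants: 4 (R)-pent-4-en-2-yl acetate; 7 ethyl (S)-4-bromo-2-[(tert-butyldimethylsilyl)oxy]butanoate
Product: 12 ethyl (2S,8R)-8-acetoxy-2-[(tert-butyldimethylsilyl)oxy]nonanoate, via B-[(4R)-4-acetoxypentyl]-9-BBN 11 (not isolated)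
Conditions: 4, 9-BBN, THF, 0 °C → rt; then 7, Pd(OAc)2 (4 mol %), PCy3 (8 mol %), K3PO4·H2O, THF, rt
Reagents that add atoms: 9-borabicyclo[3.3.1]nonane (9-BBN), B1C2CCCC1CCC2 (its atoms are in 11 only)
Why: Anti-Markovnikov hydroboration followed by B-alkyl Suzuki–Miyaura alkyl–alkyl cross-coupling, in which the electron-rich bulky PCy3 lets zerovalent palladium add to the primary C–Br bond and couple faster than β-hydride elimination; this forms the C8–C9 bond and touches neither stereocentre.

Step 8
Reactants: 12 ethyl (2S,8R)-8-acetoxy-2-[(tert-butyldimethylsilyl)oxy]nonanoate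
Product: 13 S-ethyl (2S,8R)-2-[(tert-butyldimethylsilyl)oxy]-8-hydroxynonanethioate
Conditions: AlMe3, EtSH, CH2Cl2, 0 °C → rt; then 1 M HCl
Reagents that add atoms: ethanethiol, CCS
Why: Aluminium thiolate thiolysis of esters (Me2AlSEt made in the flask) turns the ethyl ester into the S-ethyl thioester and in the same operation cleaves the acetate as S-ethyl thioacetate, freeing the C8 alcohol; the silyl ether and both stereocentres are untouched.

Step 9
Reactants: 13 S-ethyl (2S,8R)-2-[(tert-butyldimethylsilyl)oxy]-8-hydroxynonanethioate; 10 (2E)-3-(tributylstannyl)prop-2-enoic acid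
Product: 14 S-ethyl (2S,8R)-2-[(tert-butyldimethylsilyl)oxy]-8-{[(2E)-3-(tributylstannyl)prop-2-enoyl]oxy}nonanethioate
Conditions: DCC, DMAP (10 mol %), CH2Cl2, 0 °C → rt
Reagents that add atoms: none
Why: Steglich esterification of the only free hydroxyl with retention at the carbinol carbon; the thioester and vinylstannane are inert under these neutral conditions.

Step 10
Reactants: 14 S-ethyl (2S,8R)-2-[(tert-butyldimethylsilyl)oxy]-8-{[(2E)-3-(tributylstannyl)prop-2-enoyl]oxy}nonanethioate
Product: 15 (3E,6S,12R)-6-[(tert-butyldimethylsilyl)oxy]-12-methyl-1-oxacyclododec-3-ene-2,5-dione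
Conditions: Pd2(dba)3 (10 mol %), P(2-furyl)3 (40 mol %), CuO2PPh2 (2 equiv), THF, 50 °C, 0.002 M (syringe pump)
Reagents that add atoms: none
Why: Liebeskind–Srogl-type acyl cross-coupling run as a macrocyclisation: zerovalent palladium inserts into the C(acyl)–S bond activated by the thiophilic cuprous phosphinate, the vinyl group passes from tin to palladium with retention of the E geometry, and reductive elimination forms the C4–C5 bond and the 12-membered ring under neutral conditions that leave the α-silyloxy stereocentre intact.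

Step 11
Reactants: 15 (3E,6S,12R)-6-[(tert-butyldimethylsilyl)oxy]-12-methyl-1-oxacyclododec-3-ene-2,5-dione
Product: 16 (3E,6S,12R)-6-hydroxy-12-methyl-1-oxacyclododec-3-ene-2,5-dione
Conditions: HF·pyridine, pyridine, THF, 0 °C → rt
Reagents that add atoms: none
Why: Buffered fluoride desilylation, which avoids the basic conditions that would isomerise the enone or epimerise the α-hydroxy ketone.

Step 12
Reactants: 16 (3E,6S,12R)-6-hydroxy-12-methyl-1-oxacyclododec-3-ene-2,5-dione (2 equiv); 17 hydrogen sulfide
Product: 19 thiocladospolide F, (3S,3'S,6S,6'S,12R,12'R)-3,3'-sulfanediylbis(6-hydroxy-12-methyl-1-oxacyclododecane-2,5-dione), via thiol mono-adduct 18 (not isolated)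
Conditions: Sc(OTf)3 (10 mol %), Ph-pybox [2,6-bis(4-phenyl-4,5-dihydrooxazol-2-yl)pyridine] (12 mol %, the enantiomer that delivers 19), H2S (0.8 M in THF, 0.50 equiv, slow addition), 2,6-lutidine (10 mol %), CH2Cl2, −40 → −20 °C
Reagents that add atoms: none
Why: Proposed new method: a chiral scandium–pybox Lewis acid links two α′-hydroxy enones through H2S in a catalyst-controlled double sulfa-Michael addition; trivalent scandium binds the C5 carbonyl and C6 hydroxyl of 16 as a five-membered chelate, which lowers the enone LUMO, directs sulfur to C3 (β to the chelated ketone) and lets the ligand phenyl groups shield one π-face, so that H2S and then the more nucleophilic thiol 18 add with the same facial sense to give the 3S,3'S sulfide, while the hard oxophilic metal is not poisoned by sulfur and lutidine shuttles the proton to the scandium enolate; the closest known reactions are chiral Lewis acid (scandium, nickel) catalysed enantioselective sulfa-Michael additions of thiols to chelating enoyl acceptors, two-point Lewis acid activation of α′-hydroxy enones toward carbon and nitrogen nucleophiles, and the uncatalysed base-mediated double addition of sulfide to enones.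

## Compound list

1 | (R)-2-methyloxirane ((R)-propylene oxide) | C[C@@H]1CO1 | starting material
2 | vinylmagnesium bromide | C=C[Mg]Br | starting material
3 | (R)-pent-4-en-2-ol | C[C@@H](O)CC=C | intermediate
4 | (R)-pent-4-en-2-yl acetate | C[C@@H](OC(C)=O)CC=C | intermediate
5 | (S)-3-hydroxyoxolan-2-one | O[C@H]1CCOC1=O | starting material
6 | ethyl (S)-4-bromo-2-hydroxybutanoate | CCOC(=O)[C@@H](O)CCBr | intermediate
7 | ethyl (S)-4-bromo-2-[(tert-butyldimethylsilyl)oxy]butanoate | CCOC(=O)[C@@H](O[Si](C)(C)C(C)(C)C)CCBr | intermediate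
8 | ethyl propiolate | C#CC(=O)OCC | starting material
9 | ethyl (2E)-3-(tributylstannyl)prop-2-enoate | CCCC[Sn](CCCC)(CCCC)/C=C/C(=O)OCC | intermediate
10 | (2E)-3-(tributylstannyl)prop-2-enoic acid | CCCC[Sn](CCCC)(CCCC)/C=C/C(=O)O | intermediate
11 | B-[(4R)-4-acetoxypentyl]-9-borabicyclo[3.3.1]nonane | C[C@@H](OC(C)=O)CCCB1C2CCCC1CCC2 | intermediate (not isolated)
12 | ethyl (2S,8R)-8-acetoxy-2-[(tert-butyldimethylsilyl)oxy]nonanoate | CCOC(=O)[C@@H](O[Si](C)(C)C(C)(C)C)CCCCC[C@@H](C)OC(C)=O | intermediate
13 | S-ethyl (2S,8R)-2-[(tert-butyldimethylsilyl)oxy]-8-hydroxynonanethioate | CCSC(=O)[C@@H](O[Si](C)(C)C(C)(C)C)CCCCC[C@@H](C)O | intermediate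
14 | S-ethyl (2S,8R)-2-[(tert-butyldimethylsilyl)oxy]-8-{[(2E)-3-(tributylstannyl)prop-2-enoyl]oxy}nonanethioate | CCSC(=O)[C@@H](O[Si](C)(C)C(C)(C)C)CCCCC[C@@H](C)OC(=O)/C=C/[Sn](CCCC)(CCCC)CCCC | intermediate
15 | (3E,6S,12R)-6-[(tert-butyldimethylsilyl)oxy]-12-methyl-1-oxacyclododec-3-ene-2,5-dione | C[C@@H]1CCCCC[C@H](O[Si](C)(C)C(C)(C)C)C(=O)/C=C/C(=O)O1 | intermediate
16 | (3E,6S,12R)-6-hydroxy-12-methyl-1-oxacyclododec-3-ene-2,5-dione | C[C@@H]1CCCCC[C@H](O)C(=O)/C=C/C(=O)O1 | intermediate
17 | hydrogen sulfide | S | starting material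
18 | (3S,6S,12R)-6-hydroxy-12-methyl-3-sulfanyl-1-oxacyclododecane-2,5-dione | C[C@@H]1CCCCC[C@H](O)C(=O)C[C@H](S)C(=O)O1 | intermediate (not isolated)
19 | thiocladospolide F, (3S,3'S,6S,6'S,12R,12'R)-3,3'-sulfanediylbis(6-hydroxy-12-methyl-1-oxacyclododecane-2,5-dione) | C[C@@H]1CCCCC[C@H](O)C(=O)C[C@H](S[C@H]2CC(=O)[C@@H](O)CCCCC[C@@H](C)OC2=O)C(=O)O1 | target

## Step count

Total step count: 12.
Longest linear sequence: 8 steps (1, 2, 7, 8, 9, 10, 11, 12; the branch through steps 3 and 4 is equally long). The branch through steps 5 and 6 joins at step 9.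

## The three steps most likely to fail

**Step 12 (the proposed new method).** Catalyst control may be weak (comparing the two ligand antipodes is the immediate control experiment), or retro-Michael equilibration may erode the ratio. The fallback uses known chemistry; it sets out from 16 and comes back at thiol 18, then reaches 19. Conjugate addition of thioacetic acid to 16 (AcSH, Et3N cat., CH2Cl2, 0 °C; substrate-controlled, 3S adduct separated by chromatography) gives S-[(3S,6S,12R)-6-hydroxy-12-methyl-2,5-dioxo-1-oxacyclododecan-3-yl] ethanethioate F1. Chemoselective S-deacetylation with hydrazine acetate (degassed DMF, 0 °C) gives thiol 18, now isolated. Base-catalysed thia-Michael addition of 18 to a second equivalent of 16 (Et3N 10 mol %, CH2Cl2, 0 °C) gives 19. Because thiol addition is reversible, the mixture can be equilibrated toward the most stable diastereomer.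

**Step 10 (macrocyclising acyl coupling).** Oligomerisation, protodestannylation or slow oxidative addition into the S-ethyl thioester may limit the yield. The fallback closes the same C4–C5 bond by a nickel-catalysed, chromium-mediated Nozaki–Hiyama–Kishi reaction; it sets out from 13 and comes back at 15.
- Fukuyama reduction of 13 (Et3SiH, Pd/C, acetone, rt) gives (2S,8R)-2-[(tert-butyldimethylsilyl)oxy]-8-hydroxynonanal F2.
- Esterification with commercial (E)-3-iodoacrylic acid (O=C(O)/C=C/I; N,N'-diisopropylcarbodiimide, DMAP cat., CH2Cl2, −20 °C) gives (2R,8S)-8-[(tert-butyldimethylsilyl)oxy]-9-oxononan-2-yl (2E)-3-iodoprop-2-enoate F3.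
- Ring closure (CrCl2, NiCl2 cat., DMSO/THF, 0.005 M, rt) gives (3E,6S,12R)-6-[(tert-butyldimethylsilyl)oxy]-5-hydroxy-12-methyl-1-oxacyclododec-3-en-2-one F4 as a mixture of C5 epimers.
- Dess–Martin oxidation (NaHCO3, CH2Cl2) converges both epimers on 15.

**Step 7 (alkyl–alkyl Suzuki coupling).** β-Hydride elimination from the alkylpalladium or sluggish transmetalation may intervene. The fallback builds the same bond by olefination and hydrogenation; it sets out from borane 11 (made from 4 as in step 7) and bromide 7 and comes back at 12.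
- Oxidation of 11 (NaBO3·4H2O, THF/H2O) gives (R)-5-hydroxypentan-2-yl acetate F5.
- Dess–Martin oxidation gives (R)-5-oxopentan-2-yl acetate F6.
- Heating 7 with PPh3 (MeCN, reflux) gives [(3S)-3-[(tert-butyldimethylsilyl)oxy]-4-ethoxy-4-oxobutyl]triphenylphosphonium bromide F7.
- Ylide formation (KN(SiMe3)2, THF, −78 °C) and Wittig reaction with F6 gives ethyl (2S,4Z,8R)-8-acetoxy-2-[(tert-butyldimethylsilyl)oxy]non-4-enoate F8.
- Hydrogenation (H2, Pd/C, EtOAc) gives 12.

## Further compounds

F1 | step 12 | S-[(3S,6S,12R)-6-hydroxy-12-methyl-2,5-dioxo-1-oxacyclododecan-3-yl] ethanethioate | C[C@@H]1CCCCC[C@H](O)C(=O)C[C@H](SC(C)=O)C(=O)O1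
F2 | step 10 | (2S,8R)-2-[(tert-butyldimethylsilyl)oxy]-8-hydroxynonanal | O=C[C@@H](O[Si](C)(C)C(C)(C)C)CCCCC[C@@H](C)O
F3 | step 10 | (2R,8S)-8-[(tert-butyldimethylsilyl)oxy]-9-oxononan-2-yl (2E)-3-iodoprop-2-enoate | O=C[C@@H](O[Si](C)(C)C(C)(C)C)CCCCC[C@@H](C)OC(=O)/C=C/I
F4 | step 10 | (3E,6S,12R)-6-[(tert-butyldimethylsilyl)oxy]-5-hydroxy-12-methyl-1-oxacyclododec-3-en-2-one (C5 epimers) | C[C@@H]1CCCCC[C@H](O[Si](C)(C)C(C)(C)C)C(O)/C=C/C(=O)O1
F5 | step 7 | (R)-5-hydroxypentan-2-yl acetate | C[C@@H](OC(C)=O)CCCO
F6 | step 7 | (R)-5-oxopentan-2-yl acetate | C[C@@H](OC(C)=O)CCC=O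
F7 | step 7 | [(3S)-3-[(tert-butyldimethylsilyl)oxy]-4-ethoxy-4-oxobutyl]triphenylphosphonium bromide | CCOC(=O)[C@@H](O[Si](C)(C)C(C)(C)C)CC[P+](c1ccccc1)(c1ccccc1)c1ccccc1.[Br-]
F8 | step 7 | ethyl (2S,4Z,8R)-8-acetoxy-2-[(tert-butyldimethylsilyl)oxy]non-4-enoate | CCOC(=O)[C@@H](O[Si](C)(C)C(C)(C)C)C/C=C\CC[C@@H](C)OC(C)=O
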